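**Plan**

- Retrosynthetic cuts, in order: (1) the C10–C11 bond of the side chain inside the 1,4-diketone, giving an aldehyde and methyl vinyl ketone; (2) the formyl carbon of that aldehyde, giving a terminal alkene and CO; (3) together, the two bonds from the benzene ring to the lactone ring, aryl C3a–C3 and aryl C7a–C1(=O), giving 3,5-dimethoxybenzyne and an O-alkyl carbamate whose O–C(=O) unit becomes the lactone ester.
- Forward: dec-9-en-1-ol is made into its N,N-diisopropylcarbamate and 3,5-dimethoxyphenol into its triflate. The two meet in one flask, where the five-membered lactone ring is built onto the existing benzene ring (no other ring is made). The chain is then lengthened by hydroformylation and a Stetter reaction.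
- Enabling feature: the C7 methoxy group lies directly beside the aryne bond (C3a≡C7a of the future benzofuranone). A carbanion therefore bonds to C3a and leaves the aryl anion on C7a, in reach of the carbamate carbonyl for five-membered ring closure. The symmetric 3,5-dimethoxyphenyl triflate can give only this aryne.
- Stereochemistry: the single stereocentre (C3, S) is set by (+)-sparteine-mediated deprotonation of the carbamate and carried into the C–aryl bond with retention. No later step touches it.

Key step: step 3

Assumption: the lithiated carbamate is taken to bond to the aryne with retention at carbon (four-centre delivery with lithium bound to the aryne), as it does with other electrophiles; if inversion were found, (−)-sparteine would be used in step 3 instead.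

**Route**

Step 1
Reactants: 1 dec-9-en-1-ol
Product: 2 dec-9-en-1-yl N,N-diisopropylcarbamate
Conditions: NaH, THF, 0 °C; N,N-diisopropylcarbamoyl chloride, reflux
Reagents that add atoms: N,N-diisopropylcarbamoyl chloride, CC(C)N(C(C)C)C(Cl)=O
Why: O-carbamoylation of the sodium alkoxide by the hindered carbamoyl chloride should be clean, and the carbamate serves later as directing group for the deprotonation and as source of the lactone carbonyl carbon.

Step 2
Reactants: 3 3,5-dimethoxyphenol
Product: 4 3,5-dimethoxyphenyl trifluoromethanesulfonate
Conditions: Tf2O, pyridine, CH2Cl2, 0 °C to 20 °C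
Reagents that add atoms: trifluoromethanesulfonic anhydride, O=S(=O)(OS(=O)(=O)C(F)(F)F)C(F)(F)F
Why: O-sulfonylation (triflation) of a phenol is routine, and in the symmetric product both positions ortho to the triflate are equivalent and flanked by a methoxy group, so only one aryne can arise from it.

Step 3
Reactants: 2 dec-9-en-1-yl N,N-diisopropylcarbamate; 4 3,5-dimethoxyphenyl trifluoromethanesulfonate
Product: 9 (3S)-5,7-dimethoxy-3-(non-8-en-1-yl)-2-benzofuran-1(3H)-one, via lithiated carbamate 5 (not isolated), via 3,5-dimethoxybenzyne 6 (not isolated), via aryllithium 7 (not isolated), via hydroxy amide 8 (not isolated)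
Conditions: s-BuLi, (+)-sparteine, Et2O, −78 °C; LiTMP (lithium 2,2,6,6-tetramethylpiperidide), THF, then 4 (slow addition), −78 °C; warm to 20 °C; 2 M HCl; crude with TsOH·H2O, toluene, 80 °C
Reagents that add atoms: none
Why: Proposed new method: (+)-sparteine-directed deprotonation gives the configurationally stable (R)-α-lithio carbamate 5, and LiTMP ortho-lithiates triflate 4 between the triflate and a methoxy group, so that loss of LiOTf releases aryne 6 at −78 °C; 5 should then add across the strained triple bond by a four-centre syn-carbolithiation with retention at carbon to give aryllithium 7, whose carbanion attacks the carbamate carbonyl and so forms the aryl–carbonyl bond. The closest known reaction types are the LiTMP-mediated generation of arynes from aryl triflates in the presence of organolithium nucleophiles with electrophilic capture of the new aryllithium, the retentive substitution of sparteine-derived lithiated carbamates, and the Parham-type anionic cyclisation of ortho-lithiated benzyl carbamates to phthalides; new here are a stereodefined sp3 α-oxy organolithium as the aryne partner and the built-in carbamate as the second electrophile. The only ring closed is the five-membered lactone ring, by 5-exo-trig attack of the aryl carbanion on the carbamate C=O; the tetrahedral adduct should open to the lithium alkoxide of hydroxy amide 8, and the acid finish re-closes it with loss of diisopropylamine, so both forms end as lactone 9. The stereocentre is controlled by the chiral diamine in the deprotonation (pro-R hydrogen removed) and by retention in the C–C bond formation, and as a benzylic carbon with both methoxy groups meta and the acyl group ortho it should not ionise under the acid. The regioselectivity needed is bonding of the carbanion to the aryne carbon remote from the flanking methoxy group: this inductively withdrawing group beside the triple bond distorts the aryne so that the distal carbon is the more linear and electrophilic one and the developing aryl anion sits next to oxygen, exactly where the carbonyl belongs, while the second methoxy group (meta to the attacked carbon) has only a weak influence. Chemoselectivity rests on LiTMP being a faster base and a far poorer aryne nucleophile than 5, on full consumption of s-BuLi before the aryne is made, and on slow addition of 4 to keep aryne and triflate concentrations low.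

Step 4
Reactants: 9 (3S)-5,7-dimethoxy-3-(non-8-en-1-yl)-2-benzofuran-1(3H)-one
Product: 10 10-[(1S)-4,6-dimethoxy-3-oxo-1,3-dihydro-2-benzofuran-1-yl]decanal
Conditions: Rh(acac)(CO)2 (cat.), Xantphos, CO/H2 (1:1, 10 bar), toluene, 80 °C
Reagents that add atoms: carbon monoxide, [C-]#[O+]
Why: Linear-selective rhodium-catalysed hydroformylation of an unhindered terminal alkene with a wide-bite-angle diphosphine should place the formyl carbon at the chain end, while the lactone, the aryl ethers and the remote stereocentre are inert.

Step 5
Reactants: 10 10-[(1S)-4,6-dimethoxy-3-oxo-1,3-dihydro-2-benzofuran-1-yl]decanal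
Product: 11 CJ-13,015, (3S)-3-(10,13-dioxotetradecyl)-5,7-dimethoxy-2-benzofuran-1(3H)-one
Conditions: methyl vinyl ketone, 3-benzyl-5-(2-hydroxyethyl)-4-methylthiazolium chloride (cat.), Et3N, EtOH, 75 °C
Reagents that add atoms: methyl vinyl ketone (but-3-en-2-one), CC(=O)C=C
Why: In this Stetter reaction the thiazolylidene carbene turns the aliphatic aldehyde into a Breslow acyl-anion equivalent that adds 1,4 to the enone and gives the 1,4-diketone directly, under conditions too weakly basic to deprotonate C3 of the phthalide.

**Compound list**

1 | dec-9-en-1-ol | OCCCCCCCCC=C | starting material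
2 | dec-9-en-1-yl N,N-diisopropylcarbamate | C=CCCCCCCCCOC(=O)N(C(C)C)C(C)C | intermediate
3 | 3,5-dimethoxyphenol | COc1cc(O)cc(OC)c1 | starting material
4 | 3,5-dimethoxyphenyl trifluoromethanesulfonate | COc1cc(OC)cc(OS(=O)(=O)C(F)(F)F)c1 | intermediate
5 | (R)-1-lithiodec-9-en-1-yl N,N-diisopropylcarbamate, held as its (+)-sparteine complex (formed in the flask) | [Li][C@H](CCCCCCCC=C)OC(=O)N(C(C)C)C(C)C | intermediate
6 | 3,5-dimethoxybenzyne, 1,2-didehydro-3,5-dimethoxybenzene (formed in the flask) | COC1=CC(OC)=CC#C1 | intermediate
7 | (S)-1-(2-lithio-3,5-dimethoxyphenyl)dec-9-en-1-yl N,N-diisopropylcarbamate (formed in the flask) | COc1cc(OC)c([Li])c(c1)[C@H](CCCCCCCC=C)OC(=O)N(C(C)C)C(C)C | intermediate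
8 | 2-[(1S)-1-hydroxydec-9-en-1-yl]-4,6-dimethoxy-N,N-di(propan-2-yl)benzamide (crude, not purified) | COc1cc(OC)c(C(=O)N(C(C)C)C(C)C)c(c1)[C@@H](O)CCCCCCCC=C | intermediate
9 | (3S)-5,7-dimethoxy-3-(non-8-en-1-yl)-2-benzofuran-1(3H)-one | COc1cc(OC)c2c(c1)[C@H](CCCCCCCC=C)OC2=O | intermediate
10 | 10-[(1S)-4,6-dimethoxy-3-oxo-1,3-dihydro-2-benzofuran-1-yl]decanal | COc1cc(OC)c2c(c1)[C@H](CCCCCCCCCC=O)OC2=O | intermediate
11 | CJ-13,015, (3S)-3-(10,13-dioxotetradecyl)-5,7-dimethoxy-2-benzofuran-1(3H)-one | COc1cc(OC)c2c(c1)[C@H](CCCCCCCCCC(=O)CCC(C)=O)OC2=O | target

**Count and risks**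

Total step count: 5. Longest linear sequence: 4 steps (steps 1, 3, 4, 5); step 2 is a one-step branch that joins at step 3.

Steps most likely to fail:

1. Step 3 (proposed new method). What may go wrong: proton transfer from the triflate or from tetramethylpiperidine to the lithiated carbamate, attack of the carbanion on the sulfonyl sulfur in place of carbolithiation, loss of configuration of the organolithium before the C–C bond forms, or sluggish anionic acyl transfer. The fallback uses known chemistry, sets out from carbamate 2 and comes back to the route at aryllithium 7. Compound 2 is lithiated as before (s-BuLi, (+)-sparteine, Et2O, −78 °C), transmetalated with Zn(OAc)2 and coupled with 1-bromo-3,5-dimethoxybenzene under zerovalent palladium catalysis (Pd2(dba)3, P(t-Bu)3·HBF4, 20 °C). This stereoretentive Negishi α-arylation should give (S)-1-(3,5-dimethoxyphenyl)dec-9-en-1-yl N,N-diisopropylcarbamate F1. Electrophilic bromination (NBS, MeCN, 0 °C) para to one methoxy group and ortho to the side chain should give (S)-1-(2-bromo-3,5-dimethoxyphenyl)dec-9-en-1-yl N,N-diisopropylcarbamate F2. Bromine–lithium exchange (n-BuLi, THF, −78 °C) then generates 7 without any aryne, and warming and the acid finish of step 3 lead to 9.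

2. Step 5. What may go wrong: acyloin self-condensation and aldol condensation of the aliphatic aldehyde, and base-induced oligomerisation of the enone, outpace the conjugate addition of the acyl-anion equivalent. The fallback sets out from aldehyde 10 and comes back at target 11. Compound 10 is treated with [2-(2-methyl-1,3-dioxolan-2-yl)ethyl]magnesium bromide (from 2-(2-bromoethyl)-2-methyl-1,3-dioxolane and Mg; THF, −78 °C, where the aldehyde is far more reactive than the lactone). This should give (3S)-3-[10-hydroxy-12-(2-methyl-1,3-dioxolan-2-yl)dodecyl]-5,7-dimethoxy-2-benzofuran-1(3H)-one F3 as a mixture of carbinol epimers. Oxidation with Dess–Martin periodinane (CH2Cl2, 20 °C) should give (3S)-5,7-dimethoxy-3-[12-(2-methyl-1,3-dioxolan-2-yl)-10-oxododecyl]-2-benzofuran-1(3H)-one F4. Ketal hydrolysis (PPTS, acetone/H2O, 50 °C) then releases the second ketone and gives 11.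

3. Step 4. What may go wrong: branched-selective formyl delivery, and migration of the double bond along the chain before CO insertion. The fallback sets out from alkene 9 and comes back at aldehyde 10. Cross-metathesis of 9 with crotonaldehyde (second-generation Hoveyda–Grubbs catalyst, CH2Cl2, 40 °C) should give (2E)-10-[(1S)-4,6-dimethoxy-3-oxo-1,3-dihydro-2-benzofuran-1-yl]dec-2-enal F5. Chemoselective hydrogenation of the conjugated C=C bond (H2, Pd/C, EtOAc, 20 °C) then gives 10.

Further compounds
F1 | step 3 | (S)-1-(3,5-dimethoxyphenyl)dec-9-en-1-yl N,N-diisopropylcarbamate | COc1cc(OC)cc(c1)[C@H](CCCCCCCC=C)OC(=O)N(C(C)C)C(C)C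
F2 | step 3 | (S)-1-(2-bromo-3,5-dimethoxyphenyl)dec-9-en-1-yl N,N-diisopropylcarbamate | COc1cc(OC)c(Br)c(c1)[C@H](CCCCCCCC=C)OC(=O)N(C(C)C)C(C)C
F3 | step 5 | (3S)-3-[10-hydroxy-12-(2-methyl-1,3-dioxolan-2-yl)dodecyl]-5,7-dimethoxy-2-benzofuran-1(3H)-one, mixture of carbinol epimers | COc1cc(OC)c2c(c1)[C@H](CCCCCCCCCC(O)CCC3(C)OCCO3)OC2=O
F4 | step 5 | (3S)-5,7-dimethoxy-3-[12-(2-methyl-1,3-dioxolan-2-yl)-10-oxododecyl]-2-benzofuran-1(3H)-one | COc1cc(OC)c2c(c1)[C@H](CCCCCCCCCC(=O)CCC3(C)OCCO3)OC2=O
F5 | step 4 | (2E)-10-[(1S)-4,6-dimethoxy-3-oxo-1,3-dihydro-2-benzofuran-1-yl]dec-2-enal | COc1cc(OC)c2c(c1)[C@H](CCCCCCC/C=C/C=O)OC2=O
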